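You are asked how double product after 5.0 d runs across the flasks below, and the quick way in is to ask what would make the row rise all the way.

| setting | Friday's | Monday's | cedar | larch | maple | alder |
|---|---|---|---|---|---|---|
| substrate | 0.053 M | 1.3 M | 0.040 M | 0.12 M | 0.40 M | 1.2 M |
| partner | 0.40 M | 0.40 M | 0.400 M | 0.400 M | 0.400 M | 0.400 M |
| remark | run made earlier | run made earlier |  |  |  |  |
| time |  |  | 5.0 d | 5.0 d | 5.0 d | 5.0 d |

| run | time / d | double product / % | substrate / % |
|---|---|---|---|
| Friday's | 0.208 | 2.9 | 83.5 |
| Friday's | 0.417 | 9.4 | 70.3 |
| Friday's | 0.625 | 16.2 | 58.4 |
| Friday's | 1.25 | 29.8 | 35.8 |
| Friday's | 2.50 | 29.6 | 15.5 |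
| Monday's | 0.500 | 4.8 | 79.6 |
| Monday's | 1.04 | 5.3 | 76.0 |
| Monday's | 1.67 | 5.3 | 74.9 |
| Monday's | 2.08 | 3.5 | 73.9 |
| Monday's | 2.50 | 4.2 | 73.9 |

(readings scatter by 0.5 percentage points)

- [double product] at the end for cedar, larch, maple, alder, in this order
- how the row runs (falls, then rises / rises, then falls / hardly changes / rises all the way / falls all the way)

- a species is counted by the substrate in it: one side product counts as two
- the numbers in the tables scatter with a standard deviation of 0.5 percentage points
- what may be going on: partner + double product -> tris adduct + by-product; substrate + double product -> side product; substrate + partner -> single product + by-product; partner + single product -> double product + by-product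
- "hardly changes" means that all values lie within two and a half points (for a concentration: within two and a half percent of the largest)

For that outcome alder must end above maple. Monday's run, close to alder's recipe, reads 4.2 % of its charge as double product at 2.50 d. At that fraction alder holds 0.0504 M, so maple would have to end below 12.6 % of its charge.

Take the symmetric chain as the zero of the scale: substrate to single product, single to double, double to tris adduct, each with the same rate constant. Its clock is the overrun half-life, the time in which double product halves against partner at its charge if that last step goes as fast as the step from substrate: 0.805 d, read from Friday's substrate at 0.625 d. With the dose defined as ln(2) times time over this half-life, the fraction standing as double product is half the dose squared, times the exponential of minus the dose. Its peak of 27.1 % lies near Friday's top reading of 29.8 %.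

Cedar has 10.0 partner per substrate, and the chain can take 3 partners per substrate, so at least 70.0 % of its partner stays. With partner held at its charge the dose is 4.30 and the fraction 12.5 %, or 0.00501 M; with partner held at that floor the dose is 3.01 and the fraction 22.3 %, or 0.00893 M, so you should take cedar as that span and not as one figure. Maple has 1.00 partner per substrate, which makes partner the limiting reagent. The chain uses about one partner per substrate for each unit of dose, so the dose stops near 1.00, at a fraction of 18.4 %, or 0.0736 M. That is more than the 12.6 % required, by a factor of 1.46, and it stands above the top of cedar's span, so the row should rise, then fall.

The forecast gave 0.0044 M, 0.029 M, 0.085 M and 0.028 M, running rises, then falls, with alder's double product one that “decays with substrate over about 4 d”.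

The flasks give 0.00471 M, 0.0298 M, 0.0849 M and 0.0313 M: rises, then falls.

    partner + double product → tris adduct + by-product (k = 0.0982 M⁻¹ h⁻¹)
    substrate + double product → side product (k = 0.0102 M⁻¹ h⁻¹)
    substrate + partner → single product + by-product (k = 0.0927 M⁻¹ h⁻¹)
    partner + single product → double product + by-product (k = 0.241 M⁻¹ h⁻¹)

In cedar, double product has a half-life of 0.74 d by the tris step alone at charged partner, beside the 0.805 d reckoned above and short against 5.0 d, and at the end it is made at 0.343 of the rate at which it is used. In maple, which has the same partner charge, with 0.45 % of the partner left at 5.00 d, that half-life of 0.74 d stretches to 164 d, longer than 5.0 d, and tris adduct stands at 9.52 % then and 9.61 % at 50.0 d.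

(Readings and results come from a simulation from invented constants; noise was put on by code.)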